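## Retrosynthetic overview

1. The hydroquinone comes from its dimethyl ether via the quinone, the enone from oxidation of an allylic alcohol, and the β,γ-unsaturated ketone from a decarboxylative Claisen union of a Z-configured β,γ-unsaturated acid dianion with a δ-lactone.
2. The δ-lactone comes from Nozaki–Hiyama–Kishi alkenylation of a cis aldehyde ester, itself the ozonolysis product of an enantioenriched silyl enol ether.
3. Key step: one enantioselective deprotonation of a meso cis-1,5-dimethylbicyclo[3.3.0]octan-3-one fixes both vicinal quaternary carbons; the second ring (ring B) is sacrificial and is cut open afterwards.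
4. Ring order: cyclopentene ring A is bought, a cyclobutanone is fused on by [2+2], enlarged to cyclopentanone ring B, then cleaved.
5. The Z-olefin is templated by a six-membered lactone made by ring-closing metathesis and opened by copper-catalysed SN2 arylation; the arene is bought.

The amide in step 4 is taken as whichever enantiomer gives enol ether 5 as drawn.

## Route

Step 1
Reactants: 1 1,2-dimethylcyclopentene
Product: 2 racemic cis-fused 7,7-dichloro-1,5-dimethylbicyclo[3.2.0]heptan-6-one
Conditions: Cl3CCOCl, Zn–Cu couple, Et2O, sonication, 15–20 °C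
Reagents that add atoms: trichloroacetyl chloride ClC(Cl)(Cl)C(Cl)=O
Why: [2+2] cycloaddition of dichloroketene made in situ to an electron-rich tetrasubstituted olefin, suprafacial on the olefin so the two methyl-bearing quaternary carbons are formed cis.

Step 2
Reactants: 2 racemic cis-fused 7,7-dichloro-1,5-dimethylbicyclo[3.2.0]heptan-6-one
Product: 3 racemic cis-fused 2,2-dichloro-1,5-dimethylbicyclo[3.3.0]octan-3-one
Conditions: CH2N2, Et2O, MeOH (cat.), 0 °C → rt
Reagents that add atoms: diazomethane C=[N+]=[N-]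
Why: Diazomethane ring expansion of an α,α-dichlorocyclobutanone (Greene cyclopentannulation); the non-chlorinated quaternary carbon migrates with retention, so CH2 enters between the carbonyl and the ring fusion and the cis fusion is kept.

Step 3
Reactants: 3 racemic cis-fused 2,2-dichloro-1,5-dimethylbicyclo[3.3.0]octan-3-one
Product: 4 meso cis-(1R,5S)-1,5-dimethylbicyclo[3.3.0]octan-3-one
Conditions: Zn dust, AcOH, 70 °C
Reagents that add atoms: none
Why: Reductive dechlorination of an α,α-dichloroketone through zinc enolates; the product has a mirror plane, so the racemic history is erased.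

Step 4
Reactants: 4 meso cis-(1R,5S)-1,5-dimethylbicyclo[3.3.0]octan-3-one
Product: 5 (1S,5R)-1,5-dimethyl-3-(trimethylsilyloxy)bicyclo[3.3.0]oct-2-ene
Conditions: C2-symmetric bis(1-phenylethyl)amine (enantiomer as required for 5), n-BuLi, THF, −78 → 0 °C; Me3SiCl (in situ quench), then 4, −100 → −78 °C
Reagents that add atoms: chlorotrimethylsilane C[Si](C)(C)Cl
Why: Enantioselective deprotonation of a meso ketone by a C2-symmetric chiral lithium amide with in situ silyl trapping (Simpkins–Koga desymmetrisation); choosing one of the two enantiotopic α-methylene groups sets the absolute configuration of both pre-formed quaternary carbons at once.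

Step 5
Reactants: 5 (1S,5R)-1,5-dimethyl-3-(trimethylsilyloxy)bicyclo[3.3.0]oct-2-ene
Product: 7 methyl 2-[(1R,2R)-2-formyl-1,2-dimethylcyclopentyl]acetate, via aldehyde acid 6 (not isolated)
Conditions: O3, CH2Cl2/MeOH, −78 °C; Me2S, → rt; then CH2N2, Et2O, 0 °C
Reagents that add atoms: ozone O=[O+][O-]; diazomethane C=[N+]=[N-]
Why: Ozonolysis of the silyl enol ether cuts ring B into a non-enolisable neopentyl aldehyde (from the CH= carbon) and a carboxylic acid (from the C–OSi carbon), which diazomethane esterifies; the quaternary centres are not touched.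

Step 6
Reactants: 8 2-methylbut-3-yn-2-ol
Product: 10 (E)-4-iodo-2-methylbut-3-en-2-ol, via vinylstannane 9 (not isolated)
Conditions: Bu3SnH, PdCl2(PPh3)2 (2 mol%), THF, 0 °C → rt; then I2, CH2Cl2, 0 °C
Reagents that add atoms: iodine II
Why: Palladium-catalysed syn hydrostannation of the terminal alkyne gives mainly the (E)-β-stannane, and iododestannylation proceeds with retention of olefin geometry (minor α-isomer removed by chromatography).

Step 7
Reactants: 7 methyl 2-[(1R,2R)-2-formyl-1,2-dimethylcyclopentyl]acetate; 10 (E)-4-iodo-2-methylbut-3-en-2-ol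
Product: 12 (4aR,7aR)-1-[(E)-3-hydroxy-3-methylbut-1-enyl]-4a,7a-dimethylhexahydrocyclopenta[c]pyran-3(1H)-one (both C1 epimers), via hydroxy ester 11 (not isolated)
Conditions: CrCl2 (4 equiv), NiCl2 (1 mol%), DMSO, rt; aqueous work-up; then PPTS (cat.), CH2Cl2, rt
Reagents that add atoms: none
Why: Nozaki–Hiyama–Kishi reaction (zerovalent nickel inserts into the C–I bond with retention, the alkenyl group passes to trivalent chromium and adds only to the hindered aldehyde, tolerating ester and free tertiary OH), then Thorpe–Ingold-assisted lactonisation; the new carbinol centre is an inconsequential epimer mixture because it becomes a ketone in step 14.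

Step 8
Reactants: 13 4-methoxy-2-methylphenol
Product: 14 2-bromo-4-methoxy-6-methylphenol
Conditions: Br2 (1.0 equiv), CH2Cl2, 0 °C
Reagents that add atoms: bromine BrBr
Why: Electrophilic aromatic bromination directed by the phenol OH, whose para position and one ortho position are blocked, so only the remaining ortho carbon reacts.

Step 9
Reactants: 14 2-bromo-4-methoxy-6-methylphenol
Product: 15 1-bromo-2,5-dimethoxy-3-methylbenzene
Conditions: MeI, K2CO3, acetone, reflux
Reagents that add atoms: iodomethane CI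
Why: Williamson O-methylation of the phenoxide.

Step 10
Reactants: 16 3-methylbut-3-enoic acid
Product: 17 prop-2-enyl 3-methylbut-3-enoate
Conditions: allyl bromide, KHCO3, DMF, rt
Reagents that add atoms: allyl bromide C=CCBr
Why: SN2 O-alkylation of the carboxylate under base too weak to move the β,γ-double bond into conjugation.

Step 11
Reactants: 17 prop-2-enyl 3-methylbut-3-enoate
Product: 18 4-methyl-3,6-dihydro-2H-pyran-2-one
Conditions: second-generation Grubbs catalyst RuCl2(=CHPh)(PCy3)(H2IMes) (2 mol%), CH2Cl2 (0.02 M), 40 °C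
Reagents that add atoms: none
Why: Ring-closing metathesis; a six-membered ring can hold the new trisubstituted double bond only in the cis sense, and this is the source of the target's Z-olefin.

Step 12
Reactants: 15 1-bromo-2,5-dimethoxy-3-methylbenzene; 18 4-methyl-3,6-dihydro-2H-pyran-2-one
Product: 20 (Z)-5-(2,5-dimethoxy-3-methylphenyl)-3-methylpent-3-enoic acid, via aryl Grignard 19 (not isolated)
Conditions: Mg turnings, THF, reflux; then 18, CuBr·SMe2 (5 mol%), THF/Me2S, −30 → 0 °C; 1 M HCl work-up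
Reagents that add atoms: none
Why: Copper-catalysed allylic substitution of an allylic lactone by an aryl Grignard reagent: the aryl group attacks SN2 at the primary allylic O–CH2 carbon (the γ-carbon is fully substituted), carboxylate leaves, and the ring-locked Z geometry passes unchanged into the open-chain acid.

Step 13
Reactants: 20 (Z)-5-(2,5-dimethoxy-3-methylphenyl)-3-methylpent-3-enoic acid; 12 (4aR,7aR)-1-[(E)-3-hydroxy-3-methylbut-1-enyl]-4a,7a-dimethylhexahydrocyclopenta[c]pyran-3(1H)-one
Product: 23 (Z)-1-[(1R,2R)-2-[(E)-1,4-dihydroxy-4-methylpent-2-enyl]-1,2-dimethylcyclopentyl]-6-(2,5-dimethoxy-3-methylphenyl)-4-methylhex-4-en-2-one (carbinol epimers), via dilithium dienediolate 21 (not isolated), via keto acid 22 (not isolated)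
Conditions: 20 (3 equiv), LiN(iPr)2 (6 equiv), THF, −78 → 0 °C; 12 (1 equiv), −78 → −20 °C; cold 1 M HCl to pH 3; toluene, 50 °C
Reagents that add atoms: none
Why: Claisen-type C-acylation of a carboxylic acid dianion at its α-carbon by the δ-lactone, then β-keto acid decarboxylation with kinetic α-protonation, which leaves the untouched Z double bond out of conjugation; the excess dianion covers the free tertiary OH and the acidic keto acid, and unreacted 20 is recovered by bicarbonate extraction.

Step 14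
Reactants: 23 (Z)-1-[(1R,2R)-2-[(E)-1,4-dihydroxy-4-methylpent-2-enyl]-1,2-dimethylcyclopentyl]-6-(2,5-dimethoxy-3-methylphenyl)-4-methylhex-4-en-2-one
Product: 24 (E)-1-[(1R,2R)-2-[(Z)-6-(2,5-dimethoxy-3-methylphenyl)-4-methyl-2-oxohex-4-enyl]-1,2-dimethylcyclopentyl]-4-hydroxy-4-methylpent-2-en-1-one
Conditions: Dess–Martin periodinane, pyridine, CH2Cl2, 0 °C → rt
Reagents that add atoms: none
Why: Dess–Martin oxidation of the secondary allylic alcohol (both epimers converge) to the E-enone; the tertiary alcohol cannot be oxidised and the buffered conditions spare the β,γ-unsaturated ketone.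

Step 15
Reactants: 24 (E)-1-[(1R,2R)-2-[(Z)-6-(2,5-dimethoxy-3-methylphenyl)-4-methyl-2-oxohex-4-enyl]-1,2-dimethylcyclopentyl]-4-hydroxy-4-methylpent-2-en-1-one
Product: 25 2-[(Z)-6-[(1R,2R)-2-[(E)-4-hydroxy-4-methylpent-2-enoyl]-1,2-dimethylcyclopentyl]-3-methyl-5-oxohex-2-enyl]-6-methylcyclohexa-2,5-diene-1,4-dione
Conditions: (NH4)2Ce(NO3)6 (2.5 equiv), MeCN/H2O, 0 °C, 15 min
Reagents that add atoms: water O
Why: Oxidative demethylation of a hydroquinone dimethyl ether to the para-quinone by two one-electron oxidations with tetravalent cerium, water supplying the quinone oxygens; it is fast at 0 °C, so olefins, ketones and the tertiary alcohol survive.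

Step 16
Reactants: 25 2-[(Z)-6-[(1R,2R)-2-[(E)-4-hydroxy-4-methylpent-2-enoyl]-1,2-dimethylcyclopentyl]-3-methyl-5-oxohex-2-enyl]-6-methylcyclohexa-2,5-diene-1,4-dione
Product: 26 (E)-1-[(1R,2R)-2-[(Z)-6-(2,5-dihydroxy-3-methylphenyl)-4-methyl-2-oxohex-4-enyl]-1,2-dimethylcyclopentyl]-4-hydroxy-4-methylpent-2-en-1-one
Conditions: Na2S2O4, Et2O/H2O, rt, under argon
Reagents that add atoms: none
Why: Dithionite reduction of the quinone to the hydroquinone, mild enough to leave the enone and the ketone alone.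

## Compound list

1 | 1,2-dimethylcyclopentene | CC1=C(C)CCC1 | starting material
2 | racemic cis-fused 7,7-dichloro-1,5-dimethylbicyclo[3.2.0]heptan-6-one (one enantiomer written) | ClC1(Cl)[C@@]2(C)CCC[C@@]2(C)C1=O | intermediate
3 | racemic cis-fused 2,2-dichloro-1,5-dimethylbicyclo[3.3.0]octan-3-one (one enantiomer written) | ClC1(Cl)[C@@]2(C)CCC[C@@]2(C)CC1=O | intermediate
4 | meso cis-(1R,5S)-1,5-dimethylbicyclo[3.3.0]octan-3-one | C1[C@@]2(C)CCC[C@@]2(C)CC1=O | intermediate
5 | (1S,5R)-1,5-dimethyl-3-(trimethylsilyloxy)bicyclo[3.3.0]oct-2-ene | C1[C@@]2(C)CCC[C@@]2(C)C=C1O[Si](C)(C)C | intermediate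
6 | 2-[(1R,2R)-2-formyl-1,2-dimethylcyclopentyl]acetic acid | OC(=O)C[C@@]1(C)CCC[C@@]1(C)C=O | intermediate
7 | methyl 2-[(1R,2R)-2-formyl-1,2-dimethylcyclopentyl]acetate | COC(=O)C[C@@]1(C)CCC[C@@]1(C)C=O | intermediate
8 | 2-methylbut-3-yn-2-ol | CC(C)(O)C#C | starting material
9 | (E)-2-methyl-4-(tributylstannyl)but-3-en-2-ol | CCCC[Sn](CCCC)(CCCC)/C=C/C(C)(C)O | intermediate
10 | (E)-4-iodo-2-methylbut-3-en-2-ol | CC(C)(O)/C=C/I | intermediate
11 | methyl 2-[(1R,2R)-2-[(E)-1,4-dihydroxy-4-methylpent-2-enyl]-1,2-dimethylcyclopentyl]acetate (carbinol epimers) | COC(=O)C[C@@]1(C)CCC[C@@]1(C)C(O)/C=C/C(C)(C)O | intermediate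
12 | (4aR,7aR)-1-[(E)-3-hydroxy-3-methylbut-1-enyl]-4a,7a-dimethylhexahydrocyclopenta[c]pyran-3(1H)-one (C1 epimers) | O=C1C[C@@]2(C)CCC[C@@]2(C)C(/C=C/C(C)(C)O)O1 | intermediate
13 | 4-methoxy-2-methylphenol | COc1ccc(O)c(C)c1 | starting material
14 | 2-bromo-4-methoxy-6-methylphenol | COc1cc(C)c(O)c(Br)c1 | intermediate
15 | 1-bromo-2,5-dimethoxy-3-methylbenzene | COc1cc(C)c(OC)c(Br)c1 | intermediate
16 | 3-methylbut-3-enoic acid | CC(=C)CC(=O)O | starting material
17 | prop-2-enyl 3-methylbut-3-enoate | CC(=C)CC(=O)OCC=C | intermediate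
18 | 4-methyl-3,6-dihydro-2H-pyran-2-one | CC1=CCOC(=O)C1 | intermediate
19 | (2,5-dimethoxy-3-methylphenyl)magnesium bromide | COc1cc(C)c(OC)c([Mg]Br)c1 | intermediate
20 | (Z)-5-(2,5-dimethoxy-3-methylphenyl)-3-methylpent-3-enoic acid | C/C(=C/Cc1cc(OC)cc(C)c1OC)CC(=O)O | intermediate
21 | dilithium (3Z)-5-(2,5-dimethoxy-3-methylphenyl)-3-methylpenta-1,3-diene-1,1-diolate | [Li+].[Li+].C/C(=C/Cc1cc(OC)cc(C)c1OC)C=C([O-])[O-] | intermediate
22 | (Z)-2-[2-[(1R,2R)-2-[(E)-1,4-dihydroxy-4-methylpent-2-enyl]-1,2-dimethylcyclopentyl]acetyl]-5-(2,5-dimethoxy-3-methylphenyl)-3-methylpent-3-enoic acid (epimer mixture) | C/C(=C/Cc1cc(OC)cc(C)c1OC)C(C(=O)O)C(=O)C[C@@]1(C)CCC[C@@]1(C)C(O)/C=C/C(C)(C)O | intermediate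
23 | (Z)-1-[(1R,2R)-2-[(E)-1,4-dihydroxy-4-methylpent-2-enyl]-1,2-dimethylcyclopentyl]-6-(2,5-dimethoxy-3-methylphenyl)-4-methylhex-4-en-2-one (carbinol epimers) | C/C(=C/Cc1cc(OC)cc(C)c1OC)CC(=O)C[C@@]1(C)CCC[C@@]1(C)C(O)/C=C/C(C)(C)O | intermediate
24 | (E)-1-[(1R,2R)-2-[(Z)-6-(2,5-dimethoxy-3-methylphenyl)-4-methyl-2-oxohex-4-enyl]-1,2-dimethylcyclopentyl]-4-hydroxy-4-methylpent-2-en-1-one | C/C(=C/Cc1cc(OC)cc(C)c1OC)CC(=O)C[C@@]1(C)CCC[C@@]1(C)C(=O)/C=C/C(C)(C)O | intermediate
25 | 2-[(Z)-6-[(1R,2R)-2-[(E)-4-hydroxy-4-methylpent-2-enoyl]-1,2-dimethylcyclopentyl]-3-methyl-5-oxohex-2-enyl]-6-methylcyclohexa-2,5-diene-1,4-dione | C/C(=C/CC1=CC(=O)C=C(C)C1=O)CC(=O)C[C@@]1(C)CCC[C@@]1(C)C(=O)/C=C/C(C)(C)O | intermediate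
26 | (E)-1-[(1R,2R)-2-[(Z)-6-(2,5-dihydroxy-3-methylphenyl)-4-methyl-2-oxohex-4-enyl]-1,2-dimethylcyclopentyl]-4-hydroxy-4-methylpent-2-en-1-one | C/C(=C/Cc1cc(O)cc(C)c1O)CC(=O)C[C@@]1(C)CCC[C@@]1(C)C(=O)/C=C/C(C)(C)O | target

## Step count and risks

Total step count: 16. Longest linear sequence: 10 steps (1, 2, 3, 4, 5, 7, 13, 14, 15, 16).

**Step 4 (enantioselective deprotonation).** The α-methylenes are neopentyl and flanked by angular methyls, so both the level and the sense of induction are unproven on this substrate. The fallback replaces asymmetric synthesis by resolution and sets out from 4. Unselective enolisation with LiN(iPr)2 and Me3SiCl gives the racemic silyl enol ether F1. Ozonolysis (O3; Me2S) and esterification with CH2N2 give the racemic aldehyde ester F2. Preparative supercritical-fluid chromatography on an amylose tris(3,5-dimethylphenylcarbamate) phase separates the enantiomers, and the (1R,2R)-enantiomer is 7, where the route is rejoined. The same separation can polish 7 if step 4 gives only a moderate enantiomeric excess.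

**Step 12 (copper-catalysed lactone opening).** The Grignard reagent may instead add to the lactone carbonyl or enolise the doubly activated α-methylene. The fallback removes the carbonyl from the electrophile and sets out from 18. LiAlH4 reduction gives (Z)-3-methylpent-2-ene-1,5-diol F3. Corey–Kim chlorination (N-chlorosuccinimide, Me2S, −20 °C) converts only the allylic hydroxyl and gives (Z)-5-chloro-3-methylpent-3-en-1-ol F4. Coupling with an excess of Grignard reagent 19 under Li2CuCl4 catalysis gives (Z)-5-(2,5-dimethoxy-3-methylphenyl)-3-methylpent-3-en-1-ol F5. Oxidation (TEMPO/PhI(OAc)2, then NaClO2) returns the route at 20.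

**Step 13 (dianion acylation and decarboxylation).** The dianion may enolise lactone 12 instead of adding to it, or acylate at its γ-carbon. The fallback swaps the Claisen union for an aldol addition to an aldehyde and sets out from 20 and 12. Acid 20 is converted into prop-2-enyl (Z)-5-(2,5-dimethoxy-3-methylphenyl)-3-methylpent-3-enoate F6 (allyl bromide, KHCO3). Lactone 12 is reduced with iBu2AlH at −78 °C to the lactol F7. The lithium enolate of F6 (LiN(SiMe3)2, excess) adds to the open hydroxy aldehyde form of F7 to give the aldol adduct F8. Dess–Martin oxidation of both secondary carbinols gives the β-keto allyl ester F9. Deallylation with zerovalent palladium (Pd(PPh3)4, HCO2H, Et3N, THF, rt) and loss of CO2 give 24, where the route is rejoined.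

## Further compounds

F1 | step 4 | racemic 1,5-dimethyl-3-(trimethylsilyloxy)bicyclo[3.3.0]oct-2-ene (both enantiomers written) | C1[C@@]2(C)CCC[C@@]2(C)C=C1O[Si](C)(C)C.C1[C@]2(C)CCC[C@]2(C)C=C1O[Si](C)(C)C
F2 | step 4 | racemic methyl 2-(cis-2-formyl-1,2-dimethylcyclopentyl)acetate (both enantiomers written) | COC(=O)C[C@@]1(C)CCC[C@@]1(C)C=O.COC(=O)C[C@]1(C)CCC[C@]1(C)C=O
F3 | step 12 | (Z)-3-methylpent-2-ene-1,5-diol | C/C(=C/CO)CCO
F4 | step 12 | (Z)-5-chloro-3-methylpent-3-en-1-ol | C/C(=C/CCl)CCO
F5 | step 12 | (Z)-5-(2,5-dimethoxy-3-methylphenyl)-3-methylpent-3-en-1-ol | C/C(=C/Cc1cc(OC)cc(C)c1OC)CCO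
F6 | step 13 | prop-2-enyl (Z)-5-(2,5-dimethoxy-3-methylphenyl)-3-methylpent-3-enoate | C/C(=C/Cc1cc(OC)cc(C)c1OC)CC(=O)OCC=C
F7 | step 13 | (4aR,7aR)-1-[(E)-3-hydroxy-3-methylbut-1-enyl]-4a,7a-dimethyloctahydrocyclopenta[c]pyran-3-ol (epimer mixture) | OC1C[C@@]2(C)CCC[C@@]2(C)C(/C=C/C(C)(C)O)O1
F8 | step 13 | prop-2-enyl (Z)-2-[2-[(1R,2R)-2-[(E)-1,4-dihydroxy-4-methylpent-2-enyl]-1,2-dimethylcyclopentyl]-1-hydroxyethyl]-5-(2,5-dimethoxy-3-methylphenyl)-3-methylpent-3-enoate (epimer mixture) | C/C(=C/Cc1cc(OC)cc(C)c1OC)C(C(=O)OCC=C)C(O)C[C@@]1(C)CCC[C@@]1(C)C(O)/C=C/C(C)(C)O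
F9 | step 13 | prop-2-enyl (Z)-5-(2,5-dimethoxy-3-methylphenyl)-2-[2-[(1R,2R)-2-[(E)-4-hydroxy-4-methylpent-2-enoyl]-1,2-dimethylcyclopentyl]acetyl]-3-methylpent-3-enoate (epimer mixture) | C/C(=C/Cc1cc(OC)cc(C)c1OC)C(C(=O)OCC=C)C(=O)C[C@@]1(C)CCC[C@@]1(C)C(=O)/C=C/C(C)(C)O
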